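The constants were drawn at random within sensible limits; the run is a simulation.

Slowness here has a deadline: a small loading of D turns Q into G, G binds D as D.G, E takes D.G on to X and gives D back, and meanwhile D falls away to Z.

| setting | teal | blue | green | ochre |
|---|---|---|---|---|
| Q | 0.050 M | 0.050 M | 0.050 M | 0.050 M |
| E | 1.80 equiv | 1.80 equiv | 1.80 equiv | 1.80 equiv |
| D | 0.32 mol% | 0.32 mol% | 0.32 mol% | 0.32 mol% |
| temperature | 20 °C | 60 °C | 40 °C |  |
| time | 40 h | 40 h | 40 h | 40 h |
| remark |  |  |  | at 60 °C until 12 h, from then on at 20 °C |

    D + G ⇌ D.G (K1 = 17 M⁻¹, k1 = 9600 M⁻¹ h⁻¹, Ea1 = 41.0 kJ mol⁻¹, ΔH1 = −16.0 kJ mol⁻¹)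
    E + D.G → D + X (k2 = 690 M⁻¹ h⁻¹, Ea2 = 41.0 kJ mol⁻¹)
    Q + D → D + G (k3 = 250 M⁻¹ h⁻¹, Ea3 = 57.0 kJ mol⁻¹)
    D → Z (k4 = 0.040 h⁻¹, Ea4 = 105 kJ mol⁻¹)
    (constants at 40 °C)

- all constants are for 40 °C and move with temperature by the activation energies and enthalpies

- the flask with the highest amount of X, in percent of the Q charged ("all alike" if they lie within 1.5 percentage points) (teal / blue / green / ochre / all alike)
- final X, as a percentage of the Q charged, in teal
- final X, as a percentage of the Q charged, in blue
- final X, as a percentage of the Q charged, in green
- final X, as a percentage of the Q charged, in ochre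

Follow the natural logarithm of q, the fraction of Q left, against time. I let D fade on its own and leave D.G out of the count. At the start D stands at its charge, 1.60 × 10⁻⁴ M, so Q falls pseudo-first-order and the logarithm drops in a straight line, its slope being that charge times the constant of Q + D. The knee comes at the lifetime of D, the inverse of the constant of D → Z, and behind the knee the line flattens into a level.

In blue the slope is 0.149 h⁻¹ and the lifetime 2.22 h, so the logarithm levels off 0.331 below its start. Call this drop, slope times lifetime, the reach of the catalyst: exp(−reach) is the fraction of Q the curve runs toward. In green the slope is 0.0400 h⁻¹, the lifetime 25.0 h and the reach 1.00. In teal they are 0.00898 h⁻¹, 392 h and 3.52, so teal has more reach than green, and green more than blue.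

But by a given time a flask has spent of its reach the part 1 − exp(−time/lifetime). Blue is far past its knee at 40 h and has spent 0.331. Teal is still on its straight line and has spent 0.342. Green has spent 0.798, more than either. So I reckon q at the end as 71.1% in teal, 71.8% in blue and 45.0% in green. Ochre enters the cold with 0.450% of its D by this clock, and its whole spend is 0.330. Ranked by Q spent, green comes first.

Spent Q becomes G before it becomes X. Both steps need D, so they run on one catalyst clock. Take D.G as steady and E at its charge, 0.0900 M. Then ρ, the pull of D on G over its pull on Q, is 8.37 in teal, 3.80 in green and 1.88 in blue. G is then (q − q^ρ)/(ρ − 1), and X is what remains of the charge. I commit to X of 20.1% in teal, 7.53% in blue, 40.6% in green and 7.52% in ochre, where I use blue's ρ.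

The forecast names green, with teal 18.9%, blue 7.4%, green 38% and ochre 7.6%, and its ground is this: “The catalyst's lifetime decides this”. My green stands above the forecast's, and so does my teal.

The flasks give green as the highest, with green 36.6%, teal 17.8%, ochre 7.55% and blue 7.40%. Blue left for 400 h still holds 7.40% of X and 71.8% of Q, and exp(−reach) for blue is 71.8%. The neighbour flask with 0.20 M of Q, at blue's temperature and loading, has its charge of D and so its reach multiplied by 4.00, to 1.32, and exp(−reach) there is 26.6%. That flask ends with 26.6% of its Q.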